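Larch and the south-west run hold the same substrate and activator for the same 2.5 h, but in larch half of the substrate waits until 2.0 h. I expect the two to part over age, the time a substrate molecule has spent activated.

| setting | south-west | north-west | east | north | birch | oak | elm | alder | larch |
|---|---|---|---|---|---|---|---|---|---|
| substrate | 20 mM | 10 mM | 40 mM | 20 mM | 20 mM (fed, over 2.0 h) | 20 mM | 20 mM | 20 mM (fed, over 30 min) | 20 mM (in portions, 2, over 2.0 h) |
| activator | 1.1 equiv | 1.1 equiv | 1.1 equiv | 2.2 equiv | 1.10 equiv | 1.10 equiv | 1.10 equiv (fed, over 2.0 h) | 1.10 equiv | 1.10 equiv |
| remark | run made earlier | run made earlier | run made earlier | run made earlier | all else is in the flask from the start; the feed brings no volume worth counting | everything together at the start | all else is in the flask from the start; the feed brings no volume worth counting | all else is in the flask from the start; the feed brings no volume worth counting | first portion at the start, last at 2.0 h |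
| time |  |  |  |  | 2.5 h | 2.5 h | 2.5 h | 2.5 h | 2.5 h |

- south-west (time / h: ring / %, substrate / %): 0.417: 10, 12; 0.833: 19, 2; 1.33: 30, 1; 1.50: 35, 3; 2.00: 49, 4; 2.50: 55, 4
- north-west (time / h: ring / %, substrate / %): 0.417: 9, 18; 0.833: 17, 10; 1.33: 33, 6; 1.50: 32, 6; 2.00: 45, 3; 2.50: 52, 1
- east (time / h: ring / %, substrate / %): 0.167: 5, 11; 0.500: 13, 1; 0.833: 22, 1; 1.33: 33, 0; 2.00: 46, 0; 2.50: 55, 0
- north (time / h: ring / %, substrate / %): 0.200: 3, 1; 0.667: 18, 1; 1.33: 38, 0; 2.00: 50, 0; 2.50: 57, 0

(standard deviation of a reading: 2 percentage points)

- a reading or a percentage of ring counts all its forms, free or not

- the flask with the highest amount of ring, in percent of the substrate charged ("all alike" if they lie within 1.5 percentage points) (birch / oak / elm / alder / larch / all alike)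
- final ring, as a percentage of the substrate charged, in birch
- final ring, as a percentage of the substrate charged, in oak
- final ring, as a percentage of the substrate charged, in elm
- final ring, as a percentage of the substrate charged, in alder
- final ring, as a percentage of the substrate charged, in larch

In the south-west run substrate reads 12% at 0.417 h, while ring reads 10%, so an unseen activated form stands between them. The end readings of ring are 52%, 55% and 57% in the north-west, east and north runs, against 55% in south-west. They lie close together for [substrate] from 10 mM to 40 mM and for doubled activator, so I read closing as first order.

The south-west end gives 7.21 h as the closing decade, the age over which the unclosed share falls by one power of ten. That is a closing half-life of 2.17 h. Substrate, taken as first order, reads a half-life of 0.136 h. Closing, the rate-limiting step, is slower than activation, but the second portion of larch has just 0.500 h in the flask, so I take off its mean wait before activation, 0.197 h. For the first portion I take off nothing, since the decade was read from the south-west end and holds that wait already. For larch: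

first portion, age 2.5 h: unclosed 45.0%

second portion, age 0.303 h: unclosed 90.8%

ring, by my reckoning: 32.1%

So larch ends lower than south-west.

The forecast names oak as highest: oak 55%, alder 51%, elm 39%, birch 36%, and larch 33%, within 29% to 37%, which is 0.90 percentage points above mine. Its ground: “Final ring therefore depends only on the time each molecule spends activated”.

The flasks give oak as highest: oak 54.8%, alder 50.8%, birch 36.0%, elm 34.7%, larch 33.9%.

    substrate + activator → activated form (k = 11.5 M⁻¹ min⁻¹)
    activated form → ring (k = 0.00607 min⁻¹)
    substrate + activated form → open dimer (k = 0.177 M⁻¹ min⁻¹)
    activator + ring ⇌ idle adduct, settled at all times (K = 57.0 M⁻¹)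
    crystals ⇌ ring, rate k5*(cs5 - [ring]) while solid is left; crystals form when [ring] > cs5 (solubility = 2.70 mM, k = 0.529 min⁻¹)

In larch, activation had 55% of its turnover behind it at 1.25 h, and closing had 8.8% of its turnover behind it at 0.250 h. Closing ran on while activated form stood, with 55.8% of it beside 7.93% substrate at 2.50 h. The closing decade gave 32.1% against the 33.9% found, and at 25.0 h larch holds 96.7% and oak 95.9%, so the low reading in larch belongs to the time of reading.

Read at 4.0 h, the larch neighbour has portions aged 4.0 h and, after the same wait, 1.80 h, and the closing decade gives 58.0%. The simulated flask holds 59.5%.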